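**Retrosynthetic overview**

1. The target is (2S)-5,7-dihydroxy-4'-methoxy-8-prenylflavanone; the last step only removes two MOM ethers from O5 and O7.
2. Ring C (the pyranone) is the last ring formed: O1–C8a and C4–C4a are cut together, giving a 3,5-bis(MOM-oxy)-6-prenylbenzyne (ring A) and the four-atom unit O1–C2–C3–C4 as an (S)-β-silyloxy morpholine amide that carries ring B.
3. Enabling feature: in ring A the adjacent carbons C8a and C4a carry O1 and the C4 carbonyl, and C4a is flanked by the C5 oxygen. This is the pattern left by O-attack on a 3-alkoxyaryne (nucleophile at C8a, meta to C5–O; carbanion at C4a), and that carbanion then closes six-membered ring C on C4.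
4. The aryne precursor (an o-silylaryl triflate) comes from phloroglucinol: bis-MOM ether, ortho-bromination, tert-propargyl ether, Lindlar/Claisen (puts prenyl on C8), then retro-Brook/triflation. Rings A and B are bought as arenes.
5. C2 is set by asymmetric transfer hydrogenation of a β-keto amide and carried through unchanged, because its C–O bond is never broken.

Key step: step 9

Remark: flavanone numbering is used throughout (O1, C2, C3, C4, C4a, C5–C8, C8a; the anisyl ring is ring B); the only stereocentre is C2, and the drawn configuration is (S).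

**Route**

Step 1
Reactants: 1 phloroglucinol
Product: 2 3,5-bis(methoxymethoxy)phenol
Conditions: MOMCl (2.0 equiv), i-Pr2NEt (2.2 equiv), DMF–CH2Cl2, 0 °C → rt; chromatography, mono-ether recycled
Reagents that add atoms: chloromethyl methyl ether (MOMCl), COCCl
Why: MOM protection (Williamson-type O-alkylation of the phenoxide) with two equivalents should give the bis-ether as the main component of a statistical mixture, and the three hydroxyls of 1 are equivalent, so no regiochemistry arises.

Step 2
Reactants: 2 3,5-bis(methoxymethoxy)phenol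
Product: 3 2-bromo-3,5-bis(methoxymethoxy)phenol
Conditions: NBS (1.0 equiv), CH2Cl2, −78 → −40 °C
Reagents that add atoms: N-bromosuccinimide (NBS), O=C1CCC(=O)N1Br
Why: Electrophilic aromatic bromination of the free phenol should go ortho to the hydroxyl, since the two equivalent ortho sites are less hindered than the para site between the two MOM ethers and can be reached by hydrogen-bond-guided delivery, and one equivalent at low temperature limits polybromination.

Step 3
Reactants: 3 2-bromo-3,5-bis(methoxymethoxy)phenol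
Product: 4 2-bromo-1,5-bis(methoxymethoxy)-3-[(2-methylbut-3-yn-2-yl)oxy]benzene
Conditions: 3-chloro-3-methylbut-1-yne (1.5 equiv), DBU (1.6 equiv), CuCl2 (1 mol %), MeCN, 0 °C
Reagents that add atoms: 3-chloro-3-methylbut-1-yne, C#CC(C)(C)Cl
Why: Copper-catalysed propargylic etherification (substitution of the tertiary propargylic chloride through a copper acetylide/allenylidene) should give the hindered aryl 1,1-dimethylpropargyl ether cleanly on oxygen.

Step 4
Reactants: 4 2-bromo-1,5-bis(methoxymethoxy)-3-[(2-methylbut-3-yn-2-yl)oxy]benzene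
Product: 7 2-bromo-3,5-bis(methoxymethoxy)-6-(3-methylbut-2-en-1-yl)phenol, via allyl ether 5 (not isolated), via dienone 6 (not isolated)
Conditions: H2 (1 atm), Pd/CaCO3 poisoned with Pb(OAc)2 (Lindlar catalyst), quinoline, toluene, rt; filter; then 110 °C
Reagents that add atoms: none
Why: Lindlar semi-hydrogenation should give the 1,1-dimethylallyl ether 5, whose aromatic Claisen rearrangement ([3,3]) can end productively only at the single free ortho carbon, inverting the allyl unit to a prenyl group before dienone 6 tautomerises to phenol 7; the poisoned catalyst should leave the aryl bromide alone.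

Step 5
Reactants: 7 2-bromo-3,5-bis(methoxymethoxy)-6-(3-methylbut-2-en-1-yl)phenol
Product: 11 3,5-bis(methoxymethoxy)-2-(3-methylbut-2-en-1-yl)-6-(trimethylsilyl)phenyl trifluoromethanesulfonate, via silyl ether 8 (not isolated), via aryllithium 9 (not isolated), via lithium phenoxide 10 (not isolated)
Conditions: HMDS, THF, 65 °C, then evaporate; n-BuLi (1.1 equiv), THF, −78 °C; Tf2O (1.2 equiv), −78 → 0 °C
Reagents that add atoms: hexamethyldisilazane (HMDS), C[Si](C)(C)N[Si](C)(C)C; trifluoromethanesulfonic anhydride (Tf2O), O=S(=O)(OS(=O)(=O)C(F)(F)F)C(F)(F)F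
Why: O-silylation, bromine–lithium exchange and 1,3-O→C silyl migration (retro-Brook rearrangement) should move the silyl group onto the former C–Br carbon, and trapping of the lithium phenoxide with Tf2O is the standard one-pot route to o-silylaryl triflate aryne precursors; exchange at −78 °C should outrun deprotonation of the prenyl CH2.

Step 6
Reactants: 12 ethyl 3-(4-methoxyphenyl)-3-oxopropanoate
Product: 13 1-(4-methoxyphenyl)-3-(morpholin-4-yl)propane-1,3-dione
Conditions: morpholine (1.5 equiv), DMAP (0.3 equiv), toluene, 110 °C, EtOH distilled off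
Reagents that add atoms: morpholine, C1COCCN1
Why: Thermal aminolysis of a β-keto ester (through the acylketene, assisted by DMAP) should give the β-keto amide, driven by removal of ethanol.

Step 7
Reactants: 13 1-(4-methoxyphenyl)-3-(morpholin-4-yl)propane-1,3-dione
Product: 14 (3S)-3-hydroxy-3-(4-methoxyphenyl)-1-(morpholin-4-yl)propan-1-one
Conditions: RuCl[(S,S)-TsDPEN](p-cymene) (1 mol %), HCO2H–Et3N (5:2), DMF, 40 °C
Reagents that add atoms: none
Why: Noyori asymmetric transfer hydrogenation of the aryl ketone; the (S,S)-TsDPEN ligand should deliver hydride to the face that gives the (S)-benzylic alcohol (the same sense as acetophenone to (S)-1-phenylethanol), and this centre becomes C2 of the target.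

Step 8
Reactants: 14 (3S)-3-hydroxy-3-(4-methoxyphenyl)-1-(morpholin-4-yl)propan-1-one
Product: 15 (3S)-3-(4-methoxyphenyl)-1-(morpholin-4-yl)-3-[(trimethylsilyl)oxy]propan-1-one
Conditions: TMSCl (1.2 equiv), imidazole (1.5 equiv), CH2Cl2, 0 °C; non-aqueous work-up
Reagents that add atoms: chlorotrimethylsilane (TMSCl), C[Si](C)(C)Cl
Why: Silyl ether formation masks the O–H so that the oxygen nucleophile can later be set free by fluoride with no proton source in the flask; the stereocentre is not touched.

Step 9
Reactants: 11 3,5-bis(methoxymethoxy)-2-(3-methylbut-2-en-1-yl)-6-(trimethylsilyl)phenyl trifluoromethanesulfonate; 15 (3S)-3-(4-methoxyphenyl)-1-(morpholin-4-yl)-3-[(trimethylsilyl)oxy]propan-1-one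
Product: 20 (2S)-5,7-bis(methoxymethoxy)-2-(4-methoxyphenyl)-8-(3-methylbut-2-en-1-yl)-2,3-dihydro-4H-chromen-4-one, via potassium alkoxide 16 (not isolated), via aryne 17 (not isolated), via arylpotassium 18 (not isolated), via potassium hemiaminalate 19 (not isolated)
Conditions: 15 (1.5 equiv), KF (3.5 equiv), 18-crown-6 (3.5 equiv), DME, −20 °C, slow addition of 11, then → 10 °C; AcOH, −20 °C, then pH 5 acetate buffer
Reagents that add atoms: none
Why: Proposed new method: fluoride removes both silyl groups, so 15 gives the proton-free alkoxide 16 and 11 gives aryne 17; the oxygen of 16 adds to the aryne carbon that becomes C8a, the aryl anion 18 at C4a attacks the morpholine amide carbonyl, and the tetrahedral adduct 19 holds the ketone until the acidic quench, so O1–C8a and C4–C4a are made in one operation. The closest known reaction types are the fluoride-mediated annulation of arynes with salicylates to xanthones (phenoxide addition, then acyl capture by the aryl anion), the O-arylation of aliphatic alcohols by arynes, and the Parham cyclisation of aryllithiums onto tertiary amides; what is new is an aliphatic β-silyloxy amide as the O,C-partner. Ring C closes by 6-exo-trig attack of the C4a carbanion on the amide carbon, which makes the whole event a formal [4+2] annulation of the two aryne carbons with the O1–C2–C3–C4 unit. No lasting stereocentre is created: C2 comes from 14 and keeps its configuration because the nucleophile is its own oxygen and the C2–O bond is never broken, and the epimeric hemiaminal carbon of 19 disappears on work-up. The step needs O-attack at the aryne carbon remote from the C5 methoxymethoxy group, which the inductive distortion of a 3-alkoxyaryne should secure (carbanion placed ortho to the C5 oxygen) against the modest steric bias of the C8 prenyl group, and it needs acyl capture to beat protonation, which the absence of any O–H in the flask should secure. Releasing the ketone only at the buffered quench should keep the base-labile flavanone from opening to the chalcone, which would erode C2.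

Step 10
Reactants: 20 (2S)-5,7-bis(methoxymethoxy)-2-(4-methoxyphenyl)-8-(3-methylbut-2-en-1-yl)-2,3-dihydro-4H-chromen-4-one
Product: 21 (2S)-5,7-dihydroxy-2-(4-methoxyphenyl)-8-(3-methylbut-2-en-1-yl)-2,3-dihydro-4H-chromen-4-one
Conditions: 3 M aq. HCl–MeOH (1:5), 45 °C, stopped at full conversion
Reagents that add atoms: none
Why: Acid-catalysed acetal exchange with methanol (MOM deprotection) should free both phenols, while the aryl methyl ether, the prenyl group and C2 should survive a short, mild treatment.

**Compound list**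

1 | phloroglucinol (benzene-1,3,5-triol) | Oc1cc(O)cc(O)c1 | starting material
2 | 3,5-bis(methoxymethoxy)phenol | COCOc1cc(O)cc(OCOC)c1 | intermediate
3 | 2-bromo-3,5-bis(methoxymethoxy)phenol | COCOc1cc(O)c(Br)c(OCOC)c1 | intermediate
4 | 2-bromo-1,5-bis(methoxymethoxy)-3-[(2-methylbut-3-yn-2-yl)oxy]benzene | C#CC(C)(C)Oc1cc(OCOC)cc(OCOC)c1Br | intermediate
5 | 2-bromo-1,5-bis(methoxymethoxy)-3-[(2-methylbut-3-en-2-yl)oxy]benzene | C=CC(C)(C)Oc1cc(OCOC)cc(OCOC)c1Br | intermediate
6 | 2-bromo-3,5-bis(methoxymethoxy)-6-(3-methylbut-2-en-1-yl)cyclohexa-2,4-dien-1-one (racemic at C6) | O=C1C(Br)=C(OCOC)C=C(OCOC)C1CC=C(C)C | intermediate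
7 | 2-bromo-3,5-bis(methoxymethoxy)-6-(3-methylbut-2-en-1-yl)phenol | Oc1c(Br)c(OCOC)cc(OCOC)c1CC=C(C)C | intermediate
8 | [2-bromo-3,5-bis(methoxymethoxy)-6-(3-methylbut-2-en-1-yl)phenoxy]trimethylsilane | C[Si](C)(C)Oc1c(Br)c(OCOC)cc(OCOC)c1CC=C(C)C | intermediate
9 | {2,4-bis(methoxymethoxy)-5-(3-methylbut-2-en-1-yl)-6-[(trimethylsilyl)oxy]phenyl}lithium | C[Si](C)(C)Oc1c([Li])c(OCOC)cc(OCOC)c1CC=C(C)C | intermediate
10 | lithium 3,5-bis(methoxymethoxy)-2-(3-methylbut-2-en-1-yl)-6-(trimethylsilyl)phenoxide | [Li+].[O-]c1c([Si](C)(C)C)c(OCOC)cc(OCOC)c1CC=C(C)C | intermediate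
11 | 3,5-bis(methoxymethoxy)-2-(3-methylbut-2-en-1-yl)-6-(trimethylsilyl)phenyl trifluoromethanesulfonate | C[Si](C)(C)c1c(OCOC)cc(OCOC)c(CC=C(C)C)c1OS(=O)(=O)C(F)(F)F | intermediate
12 | ethyl 3-(4-methoxyphenyl)-3-oxopropanoate | CCOC(=O)CC(=O)c1ccc(OC)cc1 | starting material
13 | 1-(4-methoxyphenyl)-3-(morpholin-4-yl)propane-1,3-dione | COc1ccc(C(=O)CC(=O)N2CCOCC2)cc1 | intermediate
14 | (3S)-3-hydroxy-3-(4-methoxyphenyl)-1-(morpholin-4-yl)propan-1-one | COc1ccc([C@@H](O)CC(=O)N2CCOCC2)cc1 | intermediate
15 | (3S)-3-(4-methoxyphenyl)-1-(morpholin-4-yl)-3-[(trimethylsilyl)oxy]propan-1-one | COc1ccc([C@@H](O[Si](C)(C)C)CC(=O)N2CCOCC2)cc1 | intermediate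
16 | potassium (1S)-1-(4-methoxyphenyl)-3-(morpholin-4-yl)-3-oxopropan-1-olate | COc1ccc([C@@H]([O-])CC(=O)N2CCOCC2)cc1.[K+] | intermediate
17 | 3,5-bis(methoxymethoxy)-6-(3-methylbut-2-en-1-yl)benzyne (1,2-didehydrobenzene) | COCOC1=CC(OCOC)=C(CC=C(C)C)C#C1 | intermediate
18 | (2-{[(1S)-1-(4-methoxyphenyl)-3-(morpholin-4-yl)-3-oxopropyl]oxy}-4,6-bis(methoxymethoxy)-3-(3-methylbut-2-en-1-yl)phenyl)potassium | COc1ccc([C@H](CC(=O)N2CCOCC2)Oc2c(CC=C(C)C)c(OCOC)cc(OCOC)c2[K])cc1 | intermediate
19 | potassium (2S)-5,7-bis(methoxymethoxy)-2-(4-methoxyphenyl)-8-(3-methylbut-2-en-1-yl)-4-(morpholin-4-yl)chroman-4-olate (both epimers at C4) | COc1ccc([C@@H]2CC([O-])(N3CCOCC3)c3c(OCOC)cc(OCOC)c(CC=C(C)C)c3O2)cc1.[K+] | intermediate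
20 | (2S)-5,7-bis(methoxymethoxy)-2-(4-methoxyphenyl)-8-(3-methylbut-2-en-1-yl)-2,3-dihydro-4H-chromen-4-one | COc1ccc([C@@H]2CC(=O)c3c(OCOC)cc(OCOC)c(CC=C(C)C)c3O2)cc1 | intermediate
21 | (2S)-5,7-dihydroxy-2-(4-methoxyphenyl)-8-(3-methylbut-2-en-1-yl)-2,3-dihydro-4H-chromen-4-one | COc1ccc([C@@H]2CC(=O)c3c(O)cc(O)c(CC=C(C)C)c3O2)cc1 | target

**Step count**

Total: 10 steps. Longest linear sequence: 7 steps (steps 1–5, 9, 10); the second branch is steps 6–8.

**Steps most likely to fail, with fallbacks**

1. Step 9. The alkoxide may attack the wrong aryne carbon (next to the C5 oxygen instead of next to the prenyl group). The aryl anion may be protonated or C-silylated before it reaches the amide. Unmasking of the alkoxide may lag behind aryne formation, so that the aryne is lost to fluoride or to itself. The fallback uses known chemistry, sets out from 7 and 13 and comes back at 20. Ketone 13 is reduced with the enantiomeric catalyst RuCl[(R,R)-TsDPEN](p-cymene) in HCO2H–Et3N to (3R)-3-hydroxy-3-(4-methoxyphenyl)-1-(morpholin-4-yl)propan-1-one F1. Mitsunobu etherification of bromophenol 7 with F1 (PPh3, DIAD, toluene, 0 °C) should proceed with inversion to (3S)-3-[2-bromo-3,5-bis(methoxymethoxy)-6-(3-methylbut-2-en-1-yl)phenoxy]-3-(4-methoxyphenyl)-1-(morpholin-4-yl)propan-1-one F2. Bromine–lithium exchange (n-BuLi, THF, −78 °C) should give (2-{[(1S)-1-(4-methoxyphenyl)-3-(morpholin-4-yl)-3-oxopropyl]oxy}-4,6-bis(methoxymethoxy)-3-(3-methylbut-2-en-1-yl)phenyl)lithium F3, which closes onto the amide (Parham cyclisation) to lithium (2S)-5,7-bis(methoxymethoxy)-2-(4-methoxyphenyl)-8-(3-methylbut-2-en-1-yl)-4-(morpholin-4-yl)chroman-4-olate F4. Quenching with AcOH and pH 5 buffer then gives 20. Here the phenol oxygen of 7 is kept as O1, so no aryne regiochemistry is involved.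

2. Step 10. Brønsted acid may cyclise the prenyl group onto the neighbouring C7 hydroxyl (chroman formation), or open and reclose ring C and so erode C2. The fallback sets out from 20 and comes back at 21. TMSOTf with 2,2'-bipyridyl (CH2Cl2, 0 °C) should convert both aryl MOM ethers into aryl silyl ethers, giving (2S)-2-(4-methoxyphenyl)-8-(3-methylbut-2-en-1-yl)-5,7-bis[(trimethylsilyl)oxy]-2,3-dihydro-4H-chromen-4-one F5. Water then hydrolyses F5 to 21, so the prenyl group never meets a free strong acid.

3. Step 2. Bromination may go para to the hydroxyl (between the two MOM ethers) or run on to polybromination of the very electron-rich ring. The fallback sets out from 2 and comes back at 3, and fixes the site by directed metalation. Phenol 2 is carbamoylated (NaH, ClCONEt2, THF) to 3,5-bis(methoxymethoxy)phenyl N,N-diethylcarbamate F6. Carbamate-directed ortho-lithiation (s-BuLi, TMEDA, THF, −78 °C) should give [2-(diethylcarbamoyloxy)-4,6-bis(methoxymethoxy)phenyl]lithium F7, which is quenched with 1,2-dibromotetrachloroethane to 2-bromo-3,5-bis(methoxymethoxy)phenyl N,N-diethylcarbamate F8. Hydrolysis (NaOH, EtOH, reflux) returns 3.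

**Further compounds**

F1 | step 9 | (3R)-3-hydroxy-3-(4-methoxyphenyl)-1-(morpholin-4-yl)propan-1-one | COc1ccc([C@H](O)CC(=O)N2CCOCC2)cc1
F2 | step 9 | (3S)-3-[2-bromo-3,5-bis(methoxymethoxy)-6-(3-methylbut-2-en-1-yl)phenoxy]-3-(4-methoxyphenyl)-1-(morpholin-4-yl)propan-1-one | COc1ccc([C@H](CC(=O)N2CCOCC2)Oc2c(Br)c(OCOC)cc(OCOC)c2CC=C(C)C)cc1
F3 | step 9 | (2-{[(1S)-1-(4-methoxyphenyl)-3-(morpholin-4-yl)-3-oxopropyl]oxy}-4,6-bis(methoxymethoxy)-3-(3-methylbut-2-en-1-yl)phenyl)lithium | COc1ccc([C@H](CC(=O)N2CCOCC2)Oc2c([Li])c(OCOC)cc(OCOC)c2CC=C(C)C)cc1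
F4 | step 9 | lithium (2S)-5,7-bis(methoxymethoxy)-2-(4-methoxyphenyl)-8-(3-methylbut-2-en-1-yl)-4-(morpholin-4-yl)chroman-4-olate (both epimers at C4) | COc1ccc([C@@H]2CC([O-])(N3CCOCC3)c3c(OCOC)cc(OCOC)c(CC=C(C)C)c3O2)cc1.[Li+]
F5 | step 10 | (2S)-2-(4-methoxyphenyl)-8-(3-methylbut-2-en-1-yl)-5,7-bis[(trimethylsilyl)oxy]-2,3-dihydro-4H-chromen-4-one | COc1ccc([C@@H]2CC(=O)c3c(O[Si](C)(C)C)cc(O[Si](C)(C)C)c(CC=C(C)C)c3O2)cc1
F6 | step 2 | 3,5-bis(methoxymethoxy)phenyl N,N-diethylcarbamate | CCN(CC)C(=O)Oc1cc(OCOC)cc(OCOC)c1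
F7 | step 2 | [2-(diethylcarbamoyloxy)-4,6-bis(methoxymethoxy)phenyl]lithium | CCN(CC)C(=O)Oc1cc(OCOC)cc(OCOC)c1[Li]
F8 | step 2 | 2-bromo-3,5-bis(methoxymethoxy)phenyl N,N-diethylcarbamate | CCN(CC)C(=O)Oc1cc(OCOC)cc(OCOC)c1Br
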